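**Retrosynthetic overview**
1. Ten-membered ring: C3=C4 (Z) by ring-closing metathesis of a seco-triene (last step).
2. γ-Lactone (C8–C17 bond, 8-OH, 17-Me): copper hydride reductive aldol of a C7 acrylate onto the C8 ketone; 6-Cl/7-O from chloride opening of an organocatalytically made C6–C7 epoxy ketone.
3. C8–C9: α-lithiated methoxyallene (acyl-anion equivalent carrying C3–C8 and C16) added to the C9 aldehyde.
4. Cyclohexene ring A: hydrogen-bond-catalysed asymmetric Diels–Alder reaction (C1, C10), then Felkin vinylation (C2) and dihydroxylation of a derived cyclohexadiene (C11, C12).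
5. Ring order: ring A (step 4), lactone (step 18), ten-membered ring (step 19).

Assumption: briarane numbering is used throughout (C15 = methyl on C1, C16 = methylene on C5, C18 = methyl on C17, C19 = lactone carbonyl, C20 = methyl on C11), α is the face of ring A carrying C2, 11-OH and 12-OAc; compounds 1 and 7 are taken as commercial, and the facial sense of 1-naphthyl-TADDOL in step 4 is not assigned in advance.

**Route**

Step 1
Reactants: 1 pent-1-yn-3-one; 2 dimethylamine
Product: 3 (E)-1-(dimethylamino)pent-1-en-3-one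
Conditions: Me2NH (2 M in THF), THF, 0 °C → rt
Reagents that add atoms: none
Why: aza-Michael addition of the secondary amine to the ynone gives the E-vinylogous amide; no stereocentre.

Step 2
Reactants: 3 (E)-1-(dimethylamino)pent-1-en-3-one
Product: 5 (1E,3Z)-3-[tert-butyl(dimethyl)silyl]oxy-N,N-dimethylpenta-1,3-dien-1-amine, via potassium dienolate 4 (not isolated)
Conditions: KN(SiMe3)2, THF, −78 °C; TBSCl, −78 °C → rt
Reagents that add atoms: tert-butyl(chloro)dimethylsilane CC(C)(C)[Si](C)(C)Cl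
Why: kinetic enolisation and O-silylation (Kozmin–Rawal aminosilyloxydiene synthesis) give the Z enol ether with the terminal methyl outside, the reactive diene geometry.

Step 3
Reactants: 6 2,2-dimethoxyacetaldehyde; 7 2-(triphenylphosphoranylidene)propanal
Product: 8 (E)-4,4-dimethoxy-2-methylbut-2-enal
Conditions: CH2Cl2, rt (6 used as its 60 % aqueous solution)
Reagents that add atoms: none
Why: Wittig olefination with a stabilised ylide is E-selective, placing the formyl group trans to the acetal carbon, which later becomes the trans C2/C9 relationship.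

Step 4
Reactants: 8 (E)-4,4-dimethoxy-2-methylbut-2-enal; 5 (1E,3Z)-3-[tert-butyl(dimethyl)silyl]oxy-N,N-dimethylpenta-1,3-dien-1-amine
Product: 10 (1S,6S)-6-(dimethoxymethyl)-1,5-dimethyl-4-oxocyclohex-2-ene-1-carbaldehyde (C5 epimers; ring C1 = C1 and ring C6 = C10), via aminosilyloxy cycloadduct 9 (not isolated)
Conditions: 1-naphthyl-TADDOL (20 mol %, enantiomer giving (1S,6S)-10), toluene, −40 → −20 °C, 48 h; then AcCl, CH2Cl2, −78 °C
Reagents that add atoms: none
Why: Proposed new method: TADDOL hydrogen-bond-catalysed Diels–Alder reaction of a 4-methyl-1-amino-3-silyloxydiene with an α-methyl-β-substituted enal; the diol donates one hydrogen bond to the s-trans enal carbonyl and a naphthyl wall blocks one face, the nucleophilic methyl-bearing diene terminus bonds first to the enal β-carbon (C10) and the amino terminus closes on the α-carbon (C1), so the E geometry becomes the trans C1/C10 pair and the catalyst fixes its absolute sense (first stereocentres; endo/exo and the C11/C14 centres are irrelevant because they are erased), after which acetyl chloride expels dimethylamine and the silyl group to give the enone; the closest known reaction is the TADDOL-catalysed Diels–Alder reaction of aminosilyloxydienes with α-substituted acroleins, not yet shown for β-substituted enals or 4-substituted dienes.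

Step 5
Reactants: 10 (1S,6S)-6-(dimethoxymethyl)-1,5-dimethyl-4-oxocyclohex-2-ene-1-carbaldehyde; 11 vinylmagnesium bromide
Product: 13 (1S)-1-[(1S,6S)-6-(dimethoxymethyl)-1,5-dimethyl-4-oxocyclohex-2-en-1-yl]prop-2-en-1-yl acetate, via bromomagnesium alkoxide 12 (not isolated)
Conditions: CH2=CHMgBr (1.05 equiv), THF, −78 °C; then Ac2O, DMAP (cat.), −78 → 0 °C
Reagents that add atoms: acetic anhydride CC(=O)OC(C)=O
Why: Grignard 1,2-addition to the neopentyl aldehyde (much faster than to the enone at −78 °C) follows the Felkin–Anh model with the C10 branch anti to the nucleophile, which gives 2S; the alkoxide is acetylated in the same pot.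

Step 6
Reactants: 13 (1S)-1-[(1S,6S)-6-(dimethoxymethyl)-1,5-dimethyl-4-oxocyclohex-2-en-1-yl]prop-2-en-1-yl acetate
Product: 14 (1S)-1-[(1S,6S)-6-(dimethoxymethyl)-4-hydroxy-1,5-dimethylcyclohex-2-en-1-yl]prop-2-en-1-yl acetate (C4 and C5 epimers)
Conditions: NaBH4, CeCl3·7H2O, MeOH, −40 °C
Reagents that add atoms: none
Why: Luche 1,2-reduction of the enone; the new carbinol centre is eliminated in the next step, so its configuration does not matter.

Step 7
Reactants: 14 (1S)-1-[(1S,6S)-6-(dimethoxymethyl)-4-hydroxy-1,5-dimethylcyclohex-2-en-1-yl]prop-2-en-1-yl acetate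
Product: 15 (1S)-1-[(1S,6S)-6-(dimethoxymethyl)-1,5-dimethylcyclohexa-2,4-dien-1-yl]prop-2-en-1-yl acetate
Conditions: Martin sulfurane Ph2S[OC(CF3)2Ph]2, CH2Cl2, 0 °C → rt
Reagents that add atoms: none
Why: sulfurane dehydration of the allylic alcohol; C1 is quaternary, so only the C11 hydrogen can be lost and the 11,13-diene is the only possible elimination product.

Step 8
Reactants: 15 (1S)-1-[(1S,6S)-6-(dimethoxymethyl)-1,5-dimethylcyclohexa-2,4-dien-1-yl]prop-2-en-1-yl acetate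
Product: 16 (1S)-1-[(1S,4R,5S,6R)-6-(dimethoxymethyl)-4,5-dihydroxy-1,5-dimethylcyclohex-2-en-1-yl]prop-2-en-1-yl acetate
Conditions: OsO4 (2 mol %), NMO (1.1 equiv), acetone/H2O, 0 °C
Reagents that add atoms: osmium tetroxide O=[Os](=O)(=O)=O; N-methylmorpholine N-oxide C[N+]1([O-])CCOCC1; water O
Why: Upjohn dihydroxylation attacks the electron-rich trisubstituted C11=C12 bond of the diene from the α-face, anti to the adjacent C10 substituent and the axial C1 methyl, giving the cis-11,12-diol (11S, 12R) and leaving C13=C14.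

Step 9
Reactants: 16 (1S)-1-[(1S,4R,5S,6R)-6-(dimethoxymethyl)-4,5-dihydroxy-1,5-dimethylcyclohex-2-en-1-yl]prop-2-en-1-yl acetate
Product: 18 (1S)-1-[(1S,4R,5S,6R)-6-formyl-1,5-dimethyl-4,5-bis(trimethylsilyloxy)cyclohex-2-en-1-yl]prop-2-en-1-yl acetate, via collidinium salt 17 (not isolated)
Conditions: TMSOTf (3.3 equiv), 2,4,6-collidine (5 equiv), CH2Cl2, −30 → 0 °C; then H2O, 0 °C
Reagents that add atoms: trimethylsilyl trifluoromethanesulfonate C[Si](C)(C)OS(=O)(=O)C(F)(F)F; water O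
Why: Fujioka-type silyl triflate/collidine acetal cleavage frees the C9 aldehyde without aqueous acid while both hydroxyls are capped as TMS ethers, which blocks retro-aldol and β-elimination of the β-hydroxy aldehyde.

Step 10
Reactants: 19 3-methoxyprop-1-yne; 20 but-3-en-2-one
Product: 22 6-methoxy-3-methylhex-1-en-4-yn-3-ol (racemic), via lithium acetylide 21 (not isolated)
Conditions: n-BuLi, THF, −78 °C; then 20, −78 °C; H2O quench
Reagents that add atoms: none
Why: 1,2-addition of a lithium acetylide to the enone carbonyl; the racemic carbinol centre is erased in the next step.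

Step 11
Reactants: 22 6-methoxy-3-methylhex-1-en-4-yn-3-ol
Product: 23 6-methoxy-3-methylidenehex-1-en-4-yne
Conditions: Burgess reagent, THF, 50 °C
Reagents that add atoms: none
Why: Burgess dehydration of the tertiary alcohol; only the methyl group has β-hydrogens, so the 2-substituted butadiene is the sole product.

Step 12
Reactants: 23 6-methoxy-3-methylidenehex-1-en-4-yne
Product: 24 6-methoxy-3-methylidenehexa-1,4,5-triene (racemic allene)
Conditions: KOtBu (20 mol %), THF/DMSO, 0 °C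
Reagents that add atoms: none
Why: base-catalysed propargyl–allene isomerisation toward the ether oxygen (the only propargylic hydrogens), as in the preparation of methoxyallene.

Step 13
Reactants: 18 (1S)-1-[(1S,4R,5S,6R)-6-formyl-1,5-dimethyl-4,5-bis(trimethylsilyloxy)cyclohex-2-en-1-yl]prop-2-en-1-yl acetate; 24 6-methoxy-3-methylidenehexa-1,4,5-triene
Product: 27 (1S)-1-[(1S,4R,5S,6S)-4,5-dihydroxy-6-[(1S,3E)-1-hydroxy-5-methylidene-2-oxohepta-3,6-dien-1-yl]-1,5-dimethylcyclohex-2-en-1-yl]prop-2-en-1-yl acetate, via lithioallene 25 (not isolated), via lithium alkoxide adduct 26 (not isolated)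
Conditions: 24 (1.5 equiv), n-BuLi (1.4 equiv), THF, −78 → −40 °C; 18, −78 °C, 30 min; then 1 M HCl, THF, 0 °C, 20 min
Reagents that add atoms: water O
Why: α-lithiated methoxyallene acts as an acyl-anion equivalent; Felkin–Anh addition to the aldehyde anti to the bulkier bis-silyloxy-bearing C11 branch sets 9S (the hindered C2 acetate is spared at −78 °C), and acid hydrolysis of the enol ether, which also removes both TMS groups, gives the (E)-α′-hydroxy enone.

Step 14
Reactants: 27 (1S)-1-[(1S,4R,5S,6S)-4,5-dihydroxy-6-[(1S,3E)-1-hydroxy-5-methylidene-2-oxohepta-3,6-dien-1-yl]-1,5-dimethylcyclohex-2-en-1-yl]prop-2-en-1-yl acetate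
Product: 28 (1S)-1-[(1S,4R,5S,6S)-4-acetoxy-6-[(1S,3E)-1-acetoxy-5-methylidene-2-oxohepta-3,6-dien-1-yl]-5-hydroxy-1,5-dimethylcyclohex-2-en-1-yl]prop-2-en-1-yl acetate
Conditions: Ac2O (3 equiv), pyridine, DMAP (cat.), CH2Cl2, 0 °C
Reagents that add atoms: acetic anhydride CC(=O)OC(C)=O
Why: DMAP-catalysed acetylation of the two secondary alcohols (C9, C12); the tertiary C11 hydroxyl is inert under these conditions.

Step 15
Reactants: 28 (1S)-1-[(1S,4R,5S,6S)-4-acetoxy-6-[(1S,3E)-1-acetoxy-5-methylidene-2-oxohepta-3,6-dien-1-yl]-5-hydroxy-1,5-dimethylcyclohex-2-en-1-yl]prop-2-en-1-yl acetate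
Product: 29 (1S)-1-[(1S,4R,5S,6S)-4-acetoxy-6-[(1S)-1-acetoxy-2-[(2S,3R)-3-(buta-1,3-dien-2-yl)oxiran-2-yl]-2-oxoethyl]-5-hydroxy-1,5-dimethylcyclohex-2-en-1-yl]prop-2-en-1-yl acetate
Conditions: (R)-α,α-bis(3,5-dimethylphenyl)prolinol (30 mol %), t-BuOOH (1.3 equiv), hexane/CH2Cl2, 4 °C
Reagents that add atoms: tert-butyl hydroperoxide CC(C)(C)OO
Why: organocatalytic Weitz–Scheffer epoxidation (Lattanzi diarylprolinol/TBHP) of the E-enone gives the trans (6R,7S)-epoxy ketone under catalyst control, the cross-conjugated diene being too electron-rich to react.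

Step 16
Reactants: 29 (1S)-1-[(1S,4R,5S,6S)-4-acetoxy-6-[(1S)-1-acetoxy-2-[(2S,3R)-3-(buta-1,3-dien-2-yl)oxiran-2-yl]-2-oxoethyl]-5-hydroxy-1,5-dimethylcyclohex-2-en-1-yl]prop-2-en-1-yl acetate
Product: 30 (1S)-1-[(1S,4R,5S,6S)-4-acetoxy-6-[(1S,3R,4S)-1-acetoxy-4-chloro-3-hydroxy-5-methylidene-2-oxohept-6-en-1-yl]-5-hydroxy-1,5-dimethylcyclohex-2-en-1-yl]prop-2-en-1-yl acetate
Conditions: pyridinium chloride (3 equiv), CH2Cl2, 0 °C → rt
Reagents that add atoms: pyridinium chloride [Cl-].c1cc[nH+]cc1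
Why: SN2 opening of the α,β-epoxy ketone by chloride at the allylic β-carbon C6 with inversion gives the anti chlorohydrin (6S,7R).

Step 17
Reactants: 30 (1S)-1-[(1S,4R,5S,6S)-4-acetoxy-6-[(1S,3R,4S)-1-acetoxy-4-chloro-3-hydroxy-5-methylidene-2-oxohept-6-en-1-yl]-5-hydroxy-1,5-dimethylcyclohex-2-en-1-yl]prop-2-en-1-yl acetate; 31 acryloyl chloride
Product: 32 (1S)-1-[(1S,4R,5S,6S)-4-acetoxy-6-[(1S,3R,4S)-1-acetoxy-4-chloro-5-methylidene-2-oxo-3-(prop-2-enoyloxy)hept-6-en-1-yl]-5-hydroxy-1,5-dimethylcyclohex-2-en-1-yl]prop-2-en-1-yl acetate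
Conditions: 2,6-lutidine, CH2Cl2, −40 → 0 °C
Reagents that add atoms: none
Why: acylation of the only free secondary hydroxyl (C7); the weak hindered base avoids β-elimination of chloride from the β-chloro ketone.

Step 18
Reactants: 32 (1S)-1-[(1S,4R,5S,6S)-4-acetoxy-6-[(1S,3R,4S)-1-acetoxy-4-chloro-5-methylidene-2-oxo-3-(prop-2-enoyloxy)hept-6-en-1-yl]-5-hydroxy-1,5-dimethylcyclohex-2-en-1-yl]prop-2-en-1-yl acetate
Product: 33 (1S)-1-[(1S,4R,5S,6S)-4-acetoxy-6-[(S)-acetoxy[(2R,3R,4R)-2-[(1S)-1-chloro-2-methylidenebut-3-en-1-yl]-3-hydroxy-4-methyl-5-oxooxolan-3-yl]methyl]-5-hydroxy-1,5-dimethylcyclohex-2-en-1-yl]prop-2-en-1-yl acetate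
Conditions: Stryker reagent [(Ph3P)CuH]6 (0.5 equiv), toluene, −40 → 0 °C; H2O quench
Reagents that add atoms: none
Why: reductive aldol cyclisation (Chiu/Lam type): conjugate hydride addition to the acrylate gives a copper enolate that closes on the adjacent C8 ketone, forming the γ-lactone with the C17 methyl cis to the new C8 hydroxyl and the bulky C9 branch trans to C6 (8R, 17R).

Step 19
Reactants: 33 (1S)-1-[(1S,4R,5S,6S)-4-acetoxy-6-[(S)-acetoxy[(2R,3R,4R)-2-[(1S)-1-chloro-2-methylidenebut-3-en-1-yl]-3-hydroxy-4-methyl-5-oxooxolan-3-yl]methyl]-5-hydroxy-1,5-dimethylcyclohex-2-en-1-yl]prop-2-en-1-yl acetate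
Product: 34 CNP0285654.2 (1S,2S,3Z,6S,7R,8R,9S,10S,11S,12R,17R)-2,9,12-triacetoxy-6-chloro-8,11-dihydroxybriara-3,5(16),13-trien-19,7-olide
Conditions: second-generation Hoveyda–Grubbs catalyst RuCl2(H2IMes)(=CH-C6H4-2-OiPr) (15 mol %), 1,4-benzoquinone (cat.), toluene (1 mM), 80 °C
Reagents that add atoms: none
Why: ring-closing metathesis between the C2 vinyl group and the terminal vinyl of the 2-substituted butadiene closes the ten-membered ring, whose size enforces the Z C3=C4 bond and leaves the exocyclic methylene in place.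

**Compound list**
1 | pent-1-yn-3-one | CCC(=O)C#C | starting material
2 | dimethylamine | CNC | starting material
3 | (E)-1-(dimethylamino)pent-1-en-3-one | CCC(=O)/C=C/N(C)C | intermediate
4 | potassium (1E,3Z)-1-(dimethylamino)penta-1,3-dien-3-olate | CN(C)/C=C/C([O-])=C/C.[K+] | intermediate
5 | (1E,3Z)-3-[tert-butyl(dimethyl)silyl]oxy-N,N-dimethylpenta-1,3-dien-1-amine | CN(C)/C=C/C(O[Si](C)(C)C(C)(C)C)=C/C | intermediate
6 | 2,2-dimethoxyacetaldehyde | COC(OC)C=O | starting material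
7 | 2-(triphenylphosphoranylidene)propanal | CC(C=O)=P(c1ccccc1)(c1ccccc1)c1ccccc1 | starting material
8 | (E)-4,4-dimethoxy-2-methylbut-2-enal | O=C/C(C)=C/C(OC)OC | intermediate
9 | Diels–Alder adduct: 4-[tert-butyl(dimethyl)silyl]oxy-6-(dimethoxymethyl)-2-(dimethylamino)-1,5-dimethylcyclohex-3-ene-1-carbaldehyde, formyl and dimethoxymethyl trans as in 10, C2 and C5 epimers | O=C[C@@]1(C)C(N(C)C)C=C(O[Si](C)(C)C(C)(C)C)C(C)[C@@H]1C(OC)OC | intermediate
10 | (1S,6S)-6-(dimethoxymethyl)-1,5-dimethyl-4-oxocyclohex-2-ene-1-carbaldehyde (C5 epimers) | O=C[C@@]1(C)C=CC(=O)C(C)[C@@H]1C(OC)OC | intermediate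
11 | vinylmagnesium bromide | C=C[Mg]Br | starting material
12 | bromomagnesium (1S)-1-[(1S,6S)-6-(dimethoxymethyl)-1,5-dimethyl-4-oxocyclohex-2-en-1-yl]prop-2-en-1-olate | C=C[C@H](O[Mg]Br)[C@@]1(C)C=CC(=O)C(C)[C@@H]1C(OC)OC | intermediate
13 | (1S)-1-[(1S,6S)-6-(dimethoxymethyl)-1,5-dimethyl-4-oxocyclohex-2-en-1-yl]prop-2-en-1-yl acetate (C5 epimers) | C=C[C@H](OC(C)=O)[C@@]1(C)C=CC(=O)C(C)[C@@H]1C(OC)OC | intermediate
14 | (1S)-1-[(1S,6S)-6-(dimethoxymethyl)-4-hydroxy-1,5-dimethylcyclohex-2-en-1-yl]prop-2-en-1-yl acetate (C4 and C5 epimers) | C=C[C@H](OC(C)=O)[C@@]1(C)C=CC(O)C(C)[C@@H]1C(OC)OC | intermediate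
15 | (1S)-1-[(1S,6S)-6-(dimethoxymethyl)-1,5-dimethylcyclohexa-2,4-dien-1-yl]prop-2-en-1-yl acetate | C=C[C@H](OC(C)=O)[C@@]1(C)C=CC=C(C)[C@@H]1C(OC)OC | intermediate
16 | (1S)-1-[(1S,4R,5S,6R)-6-(dimethoxymethyl)-4,5-dihydroxy-1,5-dimethylcyclohex-2-en-1-yl]prop-2-en-1-yl acetate | C=C[C@H](OC(C)=O)[C@@]1(C)C=C[C@@H](O)[C@@](C)(O)[C@@H]1C(OC)OC | intermediate
17 | collidinium salt: 1-[methoxy(ring A)methyl]-2,4,6-trimethylpyridinium triflate, ring A as in 18 (C9 epimers) | C=C[C@H](OC(C)=O)[C@@]1(C)C=C[C@@H](O[Si](C)(C)C)[C@@](C)(O[Si](C)(C)C)[C@@H]1C(OC)[n+]2c(C)cc(C)cc2C.[O-]S(=O)(=O)C(F)(F)F | intermediate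
18 | (1S)-1-[(1S,4R,5S,6R)-6-formyl-1,5-dimethyl-4,5-bis(trimethylsilyloxy)cyclohex-2-en-1-yl]prop-2-en-1-yl acetate | C=C[C@H](OC(C)=O)[C@@]1(C)C=C[C@@H](O[Si](C)(C)C)[C@@](C)(O[Si](C)(C)C)[C@@H]1C=O | intermediate
19 | 3-methoxyprop-1-yne | COCC#C | starting material
20 | but-3-en-2-one | CC(=O)C=C | starting material
21 | (3-methoxyprop-1-yn-1-yl)lithium | COCC#C[Li] | intermediate
22 | 6-methoxy-3-methylhex-1-en-4-yn-3-ol (racemic) | COCC#CC(C)(O)C=C | intermediate
23 | 6-methoxy-3-methylidenehex-1-en-4-yne | COCC#CC(=C)C=C | intermediate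
24 | 6-methoxy-3-methylidenehexa-1,4,5-triene (racemic allene) | COC=C=CC(=C)C=C | intermediate
25 | (1-methoxy-4-methylidenehexa-1,2,5-trien-1-yl)lithium | [Li]C(OC)=C=CC(=C)C=C | intermediate
26 | lithium (9S)-alkoxide of the allenyl carbinol: 18 with C9 bearing OLi and the 1-methoxy-4-methylidenehexa-1,2,5-trien-1-yl group | C=C[C@H](OC(C)=O)[C@@]1(C)C=C[C@@H](O[Si](C)(C)C)[C@@](C)(O[Si](C)(C)C)[C@@H]1[C@H](O[Li])C(OC)=C=CC(=C)C=C | intermediate
27 | (1S)-1-[(1S,4R,5S,6S)-4,5-dihydroxy-6-[(1S,3E)-1-hydroxy-5-methylidene-2-oxohepta-3,6-dien-1-yl]-1,5-dimethylcyclohex-2-en-1-yl]prop-2-en-1-yl acetate | C=C[C@H](OC(C)=O)[C@@]1(C)C=C[C@@H](O)[C@@](C)(O)[C@@H]1[C@H](O)C(=O)/C=C/C(=C)C=C | intermediate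
28 | (1S)-1-[(1S,4R,5S,6S)-4-acetoxy-6-[(1S,3E)-1-acetoxy-5-methylidene-2-oxohepta-3,6-dien-1-yl]-5-hydroxy-1,5-dimethylcyclohex-2-en-1-yl]prop-2-en-1-yl acetate | C=C[C@H](OC(C)=O)[C@@]1(C)C=C[C@@H](OC(C)=O)[C@@](C)(O)[C@@H]1[C@H](OC(C)=O)C(=O)/C=C/C(=C)C=C | intermediate
29 | (1S)-1-[(1S,4R,5S,6S)-4-acetoxy-6-[(1S)-1-acetoxy-2-[(2S,3R)-3-(buta-1,3-dien-2-yl)oxiran-2-yl]-2-oxoethyl]-5-hydroxy-1,5-dimethylcyclohex-2-en-1-yl]prop-2-en-1-yl acetate | C=C[C@H](OC(C)=O)[C@@]1(C)C=C[C@@H](OC(C)=O)[C@@](C)(O)[C@@H]1[C@H](OC(C)=O)C(=O)[C@H]2O[C@@H]2C(=C)C=C | intermediate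
30 | (1S)-1-[(1S,4R,5S,6S)-4-acetoxy-6-[(1S,3R,4S)-1-acetoxy-4-chloro-3-hydroxy-5-methylidene-2-oxohept-6-en-1-yl]-5-hydroxy-1,5-dimethylcyclohex-2-en-1-yl]prop-2-en-1-yl acetate | C=C[C@H](OC(C)=O)[C@@]1(C)C=C[C@@H](OC(C)=O)[C@@](C)(O)[C@@H]1[C@H](OC(C)=O)C(=O)[C@@H](O)[C@H](C(=C)C=C)Cl | intermediate
31 | acryloyl chloride | C=CC(=O)Cl | starting material
32 | (1S)-1-[(1S,4R,5S,6S)-4-acetoxy-6-[(1S,3R,4S)-1-acetoxy-4-chloro-5-methylidene-2-oxo-3-(prop-2-enoyloxy)hept-6-en-1-yl]-5-hydroxy-1,5-dimethylcyclohex-2-en-1-yl]prop-2-en-1-yl acetate | C=C[C@H](OC(C)=O)[C@@]1(C)C=C[C@@H](OC(C)=O)[C@@](C)(O)[C@@H]1[C@H](OC(C)=O)C(=O)[C@@H](OC(=O)C=C)[C@H](C(=C)C=C)Cl | intermediate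
33 | (1S)-1-[(1S,4R,5S,6S)-4-acetoxy-6-[(S)-acetoxy[(2R,3R,4R)-2-[(1S)-1-chloro-2-methylidenebut-3-en-1-yl]-3-hydroxy-4-methyl-5-oxooxolan-3-yl]methyl]-5-hydroxy-1,5-dimethylcyclohex-2-en-1-yl]prop-2-en-1-yl acetate | C=C[C@H](OC(C)=O)[C@@]1(C)C=C[C@@H](OC(C)=O)[C@@](C)(O)[C@@H]1[C@H](OC(C)=O)[C@]2(O)[C@@H](C)C(=O)O[C@H]2[C@H](C(=C)C=C)Cl | intermediate
34 | CNP0285654.2, (1S,2S,3Z,6S,7R,8R,9S,10S,11S,12R,17R)-2,9,12-triacetoxy-6-chloro-8,11-dihydroxybriara-3,5(16),13-trien-19,7-olide | C=C1/C=C\[C@H](OC(C)=O)[C@@]2(C)C=C[C@@H](OC(C)=O)[C@@](C)(O)[C@@H]2[C@H](OC(C)=O)[C@]2(O)[C@@H](C)C(=O)O[C@H]2[C@H]1Cl | target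

**Step count**
Total: 19 steps. Longest linear sequence: 15 steps (1, 2, 4–9, 13–19).

**Three steps most likely to fail**

Step 4 (the proposed new Diels–Alder reaction). The trisubstituted enal may be too unreactive or poorly face-selective under hydrogen-bond catalysis. The fallback sets out from 8 and returns at 10, using known chemistry. Commercial pent-1-en-3-one is silylated (triisopropylsilyl triflate, Et3N) to (Z)-triisopropyl(penta-1,3-dien-3-yloxy)silane F1. Compound 8 and F1 are combined under Corey's triflimide-activated o-tolyl oxazaborolidine (10–20 mol %, CH2Cl2, −78 °C), an established catalyst class for Diels–Alder reactions of 2-substituted enals with 2-silyloxydienes; the catalyst enantiomer is chosen to deliver the 1S,6S pair. This gives the silyl enol ether (1S,6S)-6-(dimethoxymethyl)-1,5-dimethyl-4-(triisopropylsilyloxy)cyclohex-3-ene-1-carbaldehyde F2. Saegusa–Ito oxidation with Pd(OAc)2 (O2, DMSO) then gives enone 10.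

Step 13 (allene addition). The C9 configuration rests on substrate control at a very hindered aldehyde, and the organolithium must spare the C2 acetate. The fallback sets out from 18 and returns at 27, and moves C9 control to a reagent. The adduct is quenched cold with buffer and isolated as the 9-epimeric allenyl carbinols F3. Buffered Dess–Martin oxidation gives the allenyl ketone F4. Reduction with (S)-Me-CBS and catecholborane (ring carbon as the large group, allenyl as the small group) gives the single (9S)-allenyl carbinol F5. Hydrolysis with 1 M HCl in THF then gives 27.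

Step 19 (ring-closing metathesis on the fully functionalised seco-lactone). The lactone and the allylic chloride may disfavour closure, or oligomers may dominate. The fallback sets out from 30 and returns at 34, and closes the ring before the lactone is built. Metathesis of the acyclic keto-chlorohydrin 30 with the same ruthenium catalyst, where the C6–C9 segment is still flexible and C8 is sp2, gives the macrocyclic keto-chlorohydrin F6. Acylation with 31 and 2,6-lutidine gives the macrocyclic acrylate F7. The Stryker reductive aldol is then run transannularly to give 34.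

Further compounds
F1 | step 4 | (Z)-triisopropyl(penta-1,3-dien-3-yloxy)silane | C=C/C(O[Si](C(C)C)(C(C)C)C(C)C)=C/C
F2 | step 4 | (1S,6S)-6-(dimethoxymethyl)-1,5-dimethyl-4-(triisopropylsilyloxy)cyclohex-3-ene-1-carbaldehyde (C5 epimers) | O=C[C@@]1(C)CC=C(O[Si](C(C)C)(C(C)C)C(C)C)C(C)[C@@H]1C(OC)OC
F3 | step 13 | 9-epimeric allenyl carbinols (neutral form of 26 without defined C9 configuration) | C=C[C@H](OC(C)=O)[C@@]1(C)C=C[C@@H](O[Si](C)(C)C)[C@@](C)(O[Si](C)(C)C)[C@@H]1C(O)C(OC)=C=CC(=C)C=C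
F4 | step 13 | allenyl ketone (C9-oxo analogue of F3) | C=C[C@H](OC(C)=O)[C@@]1(C)C=C[C@@H](O[Si](C)(C)C)[C@@](C)(O[Si](C)(C)C)[C@@H]1C(=O)C(OC)=C=CC(=C)C=C
F5 | step 13 | (9S)-allenyl carbinol (neutral form of 26) | C=C[C@H](OC(C)=O)[C@@]1(C)C=C[C@@H](O[Si](C)(C)C)[C@@](C)(O[Si](C)(C)C)[C@@H]1[C@H](O)C(OC)=C=CC(=C)C=C
F6 | step 19 | macrocyclic keto-chlorohydrin (3Z ring-closed analogue of 30: C8 ketone, 7R hydroxyl, 6S chloride) | C=C1/C=C\[C@H](OC(C)=O)[C@@]2(C)C=C[C@@H](OC(C)=O)[C@@](C)(O)[C@@H]2[C@H](OC(C)=O)C(=O)[C@@H](O)[C@H]1Cl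
F7 | step 19 | macrocyclic acrylate (7-O-prop-2-enoyl derivative of F6) | C=C1/C=C\[C@H](OC(C)=O)[C@@]2(C)C=C[C@@H](OC(C)=O)[C@@](C)(O)[C@@H]2[C@H](OC(C)=O)C(=O)[C@@H](OC(=O)C=C)[C@H]1Cl
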